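**Conventions.** Carbons keep the locants of the target throughout: C1 (quaternary ring-fusion carbon, methyl C15), C2 and C3 (ring CH2), C4 (isopropyl carbinol), C5 (ring-fusion CH), C6 (aroyloxy CH), C7 (CH2), C8 (alkene carbon, methyl C14), C9 (alkene CH), C10 (tigloyloxy CH). O4, O6 and O10 are the oxygens on these carbons. β is the face of the C15 methyl group, α the other face. C9 is absent before step 14.

**Assumption on the chemistry.** C8 in 10, 11 and 15–17, the cyclopropane carbons of 19 and C8 of 20 are carried as epimer mixtures, because all of them become trigonal or carbonyl carbons in step 14.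

## The problem

The target is a daucane-type hydroazulene: a cyclopentane (C1–C5) cis-fused through the C1–C5 bond to a cycloheptene (C1, C5–C10), with a quaternary, methyl-bearing C1 at the fusion. Five stereocentres (C1, C4, C5, C6, C10) form one chain; C15, H5, O6 and the isopropyl group lie on the β face, O4 and O10 on the α face. C1 carries no handle for later correction and has to be set absolutely. The others can follow from it: C5 is α to a carbonyl at C6 or C4 and settles in the cis fusion, C6 can be reduced by delivery from a 4α-hydroxyl, C4 by addition to the convex face, and C10 by reduction of a C10 ketone. The three oxygens have three different fates (tertiary alcohol, aryl ester, allylic enoate) and must be told apart without a long protecting-group sequence. The sensitive groups are the allylic tiglate (ionisation, acyl migration), the C6 ester (it is β to C4 and eliminates easily once C4 is a ketone), the free phenol and the tertiary alcohol. The feature that opens the route is that C10, C1, C5, C6, C7 and C8 carry oxygen at C10 and C6 (para to each other) and methyl at C1 and C8. This is the pattern of 2,6-dimethylhydroquinone with the chain C4–C3–C2 on C5. Only C9 is missing, and it sits between C10 and C8, where a C10 ketone can enolise in one direction only.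

## Retrosynthesis

**Ester and silyl bonds (26 ⇒ 25 ⇒ 22 + 23).** The phenol O–Si bond and the C10–O acyl bond are cut first, so that the allylic tiglate is made last and meets only buffered fluoride. Alcohol 22 is simpler by one ester, and the tertiary C4 hydroxyl needs no protection because it does not acylate. The forward step has to acylate a hindered secondary alcohol next to quaternary C1.

**C9 (22 ⇒ 21 ⇒ 17).** The C10 carbinol comes from enone 21, and C9 is taken out from between C8 and C10 (C8–C9 and C9–C10 cut), which gives cyclohexanone 17. Direct seven-ring construction would need a new ring synthesis. One-carbon insertion is chosen because C1 is quaternary: the C10 ketone of 17 enolises only toward C8, so the site of insertion and the position of the C8=C9 double bond are fixed by the structure. The forward sequence is silyl enol ether 18, cyclopropane 19 and FeCl3 opening.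

**C4–isopropyl and C6–O acyl bonds (17 ⇒ 16 ⇒ 15 ⇒ 11 + 14; 14 ⇒ 12).** The C4–C(isopropyl) bond is cut to ketone 16, 16 comes from alcohol 15, and the C6 ester is cut to diol 11 and acid 14 (from 12). Doing this before ring expansion keeps the organometallic step away from any alkene or allylic ester, and the C10 ketone of 16 is shielded by C1 and C8. The forward steps must acylate O6 in the presence of O4 and add isopropyl to a ketone that has a β-acyloxy group.

**C6–H and C7–H/C8–H (11 ⇒ 10 ⇒ 9).** The C6 carbinol comes from a C6 ketone by hydride delivery from the free 4α-hydroxyl, which settles both which ketone reacts and from which face. The saturated dione 10 comes from enedione 9 by Zn reduction. Enedione 9 is flat, has three stereocentres, and its C5 centre is under thermodynamic control.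

**Acetal (9 ⇒ 8).** The C6 carbonyl and the C4 hydroxyl are masked together as the enol acetal of dienone 8, so one mild hydrolysis releases both and no separate protecting groups are carried.

**C1–C2 (8 ⇒ 7), the key cut.** Cutting C1–C2 opens the cyclopentane and restores the arene, giving phenol 7 with a 2-bromoethyl chain on C4. The substrate has to decide which face of C1 is alkylated and which neighbour of C5 reacts (C1, or C6, which is para to the phenoxide oxygen and equally close to C2). With separate ethers on O6 and O4 both would depend on the rotamer about C4–C5, and the rotamer that puts the chain beside the smaller ortho substituent, the C6 oxygen, leads to C6. Joining O6 and O4 in an isopropylidene acetal removes that rotation. It holds O4 in the arene plane, leaves the chain on one face, and makes attack at C6 a bridging reaction. Compound 7 has one stereocentre.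

**Acetal, C4–H and C4–C5 (7 ⇒ 6 ⇒ 3 ⇒ 1 + 2).** The acetonide is cut to triol 6, the C4–H bond to ketone 3 (CBS reduction), and the C4–C5 bond to 2,6-dimethylhydroquinone 1 and 3-bromopropanoic acid 2 (Friedel–Crafts acylation at the only type of free ring position). The ortho-hydroxy bromide would close to a chroman with base, so every step up to the acetal is acidic or neutral, and base is first used in step 4 when O6 is tied.

## Roads not taken

**Alternative 1:** The cut is C1–C10, made while a ring C6–O bond breaks. In the forward step n-BuLi removes the C10 proton of a six-membered allylic ether, and the carbanion shifts onto C1 of a cyclopentene in a [2,3]-Wittig rearrangement to give cycloheptadienol A1. Its merits are real: the seven-membered ring, quaternary C1, the C10 carbinol and the C8=C9 alkene appear in one step with chirality transfer, and no one-carbon insertion is needed. On the seven-membered ring it is shorter than the chosen route, which spends steps 12–15 there. Its weak points are these. The shift must form a quaternary centre at a fully substituted alkene terminus, where the [1,2]-shift and decay of the α-oxy allyl anion compete. The oxygen is expelled from C6, the carbon it must end on, so O6 has to be returned by hydroboration of the C5=C6 bond of A1, which must also set C5 and C6. The enantiopure substrate needs its own multi-step synthesis. Against this directness the chosen plan sets a commercial arene that already holds O6, O10 and both methyl groups, and a C1 centre made by a plain SN2 reaction.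

**Alternative 2:** The cut is C1–C5. A trans-decalin diol monomesylate from a Wieland–Miescher-type ketone rearranges with t-BuOK, C1 moving from C6 to C5, to give the cis-fused hydroazulenone A2. On absolute control of C1 and on the certainty of the ring-forming event this road is at least as good as the chosen one. The quaternary centre comes from a well-established organocatalytic annulation, and the 1,2-shift is stereospecific, whereas the chosen key step relies on relay from C4 and on site selectivity. Its weakness is what A2 lacks: C7, C8 and C9 are bare CH2 groups, so methyl C14 and the C8=C9 alkene must be added by several C–C and redox steps, and the diol mesylate must be made with the right relative configuration. The chosen plan has every ring substituent in place from the start and adds only C9.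

**Alternative 3:** Two bonds are cut, C8–C9 and C6–C7. A diquinane enol acetate adds allene under irradiation, and retro-aldol opening of the adduct gives the 8-methylene dione A3. This road is better than the chosen one in one respect: the C4 carbinol with its isopropyl group is already present in A3, while the chosen plan adds isopropyl late to a hindered ketone beside an ester. It also creates both ring carbonyls at once. Its weak points are these. The enantiopure diquinane with three stereocentres is long to make. The regio- and facial selectivity of the allene addition is uncertain. The exocyclic methylene of A3 can move into the ring toward C9 or toward C7. The C6 and C10 ketones need opposite-face reductions with O4 silylated and unable to direct. In the chosen plan the two ketones differ from the outset (C6 next to a free 4α-hydroxyl, C10 hindered) and the alkene position follows from the single enolisation direction.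

Key step: step 4

## Route

Step 1
Reactants: 1 2,6-dimethylbenzene-1,4-diol; 2 3-bromopropanoic acid
Product: 3 3-bromo-1-(3,6-dihydroxy-2,4-dimethylphenyl)propan-1-one
Conditions: TfOH (neat), 70 °C; ice-water quench, no base
Reagents that add atoms: none
Why: Friedel–Crafts (Fries-type) acylation of an electron-rich hydroquinone in TfOH; the two free ring positions are equivalent, each ortho to the unhindered hydroxyl, and the first acyl group deactivates the ring to a second. The acidic medium keeps the ortho-hydroxy β-bromo ketone from closing to a chromanone.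

Step 2
Reactants: 3 3-bromo-1-(3,6-dihydroxy-2,4-dimethylphenyl)propan-1-one
Product: 6 2-[(1S)-3-bromo-1-hydroxypropyl]-3,5-dimethylbenzene-1,4-diol, via bis(trimethylsilyl) ether ketone 4 (not isolated), via bis(trimethylsilyl) ether carbinol 5 (not isolated)
Conditions: N,O-bis(trimethylsilyl)acetamide (BSA), CH2Cl2, rt, evaporation; (R)-Me-CBS [(R)-1-methyl-3,3-diphenyltetrahydro-1H,3H-pyrrolo[1,2-c][1,3,2]oxazaborole] (20 mol %), BH3·SMe2, THF, −20 °C; MeOH, then aq. citric acid
Reagents that add atoms: none
Why: CBS reduction of an aryl alkyl ketone of the 3-halopropiophenone type; the phenols are masked in the flask as silyl ethers so that no aryloxyborane beside the carbonyl reduces it without the catalyst. The di-ortho-substituted aryl group is the large substituent, so the (R)-catalyst should give the (S)-carbinol at C4; the methanolic acidic work-up removes the aryl silyl groups.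

Step 3
Reactants: 6 2-[(1S)-3-bromo-1-hydroxypropyl]-3,5-dimethylbenzene-1,4-diol
Product: 7 (4S)-4-(2-bromoethyl)-2,2,5,7-tetramethyl-4H-1,3-benzodioxin-6-ol
Conditions: 2,2-dimethoxypropane, pyridinium p-toluenesulfonate (PPTS, cat.), acetone, rt
Reagents that add atoms: 2,2-dimethoxypropane, COC(C)(C)OC
Why: Acid-catalysed acetalisation of a salicyl-type alcohol; only the C6 phenol and the C4 carbinol can close a six-membered dioxin, and the hindered C10 phenol stays free. The weak acid should not ionise the electron-rich benzylic C4–O bond, so the C4 configuration is kept.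

Step 4
Reactants: 7 (4S)-4-(2-bromoethyl)-2,2,5,7-tetramethyl-4H-1,3-benzodioxin-6-ol
Product: 8 (1R,4S)-4,6-(isopropylidenedioxy)-1,8-dimethylbicyclo[4.3.0]nona-5,7-dien-10-one
Conditions: t-BuOK (1.05 equiv), t-BuOH, 0.005 M, 25 to 60 °C
Reagents that add atoms: none
Why: t-BuOK turns the hindered phenol into its phenoxide, whose ortho carbon C1 displaces bromide from C2 in an intramolecular SN2 reaction, and the arene becomes a 6,6-disubstituted cyclohexa-2,4-dienone (alkylative dearomatization). The closest known reaction type is the intramolecular C-alkylation of phenoxides by tethered halides or sulfonates, including attack at an alkyl-bearing ortho carbon of 2,6-dialkylphenoxides, where the dienone persists because no proton is left for rearomatization. The cyclopentane closes in a 5-exo-tet mode; because the nucleophilic carbon and its neighbour C5 both lie in the flat arene, the chain must rise out of the ring plane, and the dioxin ring does this by holding C3 pseudoaxial (the pseudoequatorial position is blocked by peri strain with the C15 methyl). The new stereocentre C1 is controlled by C4: the acetal locks O4 in the arene plane, so C3 and C2 sit on one face only, C2 bonds to that face of C1 and the methyl group is pushed to the other, which gives (1R) from (4S) with O4 trans to C15. The step needs C- over O-alkylation, C1 over C6, and closure over elimination and oligomerisation. O-alkylation would need a seven-membered ring at an oxygen flanked by two methyl groups. C6 is para to the phenoxide oxygen and as close to C2 as C1, but attack there would pyramidalise a carbon held in the acetal ring, build a bridged 2,4-dioxabicyclo[3.2.1]octane and break the conjugation of O6 that attack at C1 keeps as a dienol ether. One equivalent of base in a protic solvent at high dilution leaves no free alkoxide for E2 and slows bimolecular alkylation.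

Step 5
Reactants: 8 (1R,4S)-4,6-(isopropylidenedioxy)-1,8-dimethylbicyclo[4.3.0]nona-5,7-dien-10-one
Product: 9 (1R,4S,5R)-4α-hydroxy-1β,8-dimethyl-cis-bicyclo[4.3.0]non-7-ene-6,10-dione
Conditions: 0.5 M aq. HCl, THF, 0 °C to rt (8 used without storage)
Reagents that add atoms: water, O
Why: Hydrolysis of an enol acetal: protonation of the dienol ether at C5, addition of water and loss of acetone free the C6 ketone and the C4 hydroxyl. C5 is set here; it is α to the C6 carbonyl and equilibrates under the acid to the cis fusion (H5 on the face of C15), the stable arrangement for an angularly methylated hydrindanone with a flattened six-membered ring.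

Step 6
Reactants: 9 (1R,4S,5R)-4α-hydroxy-1β,8-dimethyl-cis-bicyclo[4.3.0]non-7-ene-6,10-dione
Product: 10 (1R,4S,5R)-4α-hydroxy-1β,8-dimethyl-cis-bicyclo[4.3.0]nonane-6,10-dione (C8 epimers)
Conditions: Zn dust, AcOH, rt
Reagents that add atoms: none
Why: Dissolving-metal reduction of a 2-ene-1,4-dione, which accepts two electrons far more easily than an isolated ketone, so only C7=C8 is reduced. The new centre C8 forms as a mixture and is erased in step 14.

Step 7
Reactants: 10 (1R,4S,5R)-4α-hydroxy-1β,8-dimethyl-cis-bicyclo[4.3.0]nonane-6,10-dione (C8 epimers)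
Product: 11 4α,6β-dihydroxy-1β,8-dimethyl-cis-bicyclo[4.3.0]nonan-10-one (C8 epimers)
Conditions: Me4NBH(OAc)3, MeCN/AcOH, −30 to −10 °C
Reagents that add atoms: none
Why: Evans–Saksena reduction: the borohydride exchanges an acetate for the C4 hydroxyl and delivers hydride within the molecule, so only the β-hydroxy ketone carbonyl C6 is reduced and the hindered C10 ketone is left. O4 lies on the α face cis to C6, so hydride should reach C6 from the α face and give the 6β-alcohol (anti 1,3-diol).

Step 8
Reactants: 12 4-hydroxybenzoic acid
Product: 14 4-(triisopropylsilyloxy)benzoic acid, via silyl ester 13 (not isolated)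
Conditions: TIPSCl, imidazole, DMF, rt; then AcOH/THF/H2O, rt
Reagents that add atoms: chlorotriisopropylsilane, CC(C)[Si](Cl)(C(C)C)C(C)C
Why: Silylation of phenol and acid followed by selective hydrolysis of the labile silyl ester; the aryl triisopropylsilyl ether survives aqueous acetic acid.

Step 9
Reactants: 11 4α,6β-dihydroxy-1β,8-dimethyl-cis-bicyclo[4.3.0]nonan-10-one (C8 epimers); 14 4-(triisopropylsilyloxy)benzoic acid
Product: 15 4α-hydroxy-1β,8-dimethyl-6β-[4-(triisopropylsilyloxy)benzoyloxy]-cis-bicyclo[4.3.0]nonan-10-one (C8 epimers)
Conditions: DCC, 4-(dimethylamino)pyridine (DMAP, cat.), CH2Cl2, −20 to 0 °C, one equivalent of 14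
Reagents that add atoms: none
Why: Steglich esterification. The 6β-hydroxyl is an equatorial cyclohexanol trans to C4, whereas the 4α-hydroxyl sits in the concave fold of the cis-hydrindane, cis to C6 and C10, so O6 should be acylated first.

Step 10
Reactants: 15 4α-hydroxy-1β,8-dimethyl-6β-[4-(triisopropylsilyloxy)benzoyloxy]-cis-bicyclo[4.3.0]nonan-10-one (C8 epimers)
Product: 16 1β,8-dimethyl-6β-[4-(triisopropylsilyloxy)benzoyloxy]-cis-bicyclo[4.3.0]nonane-4,10-dione (C8 epimers)
Conditions: Dess–Martin periodinane, NaHCO3, CH2Cl2, 0 °C to rt
Reagents that add atoms: none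
Why: Dess–Martin oxidation of a secondary alcohol under buffered, non-basic conditions, which spares the β-aroyloxy ketone from E1cB elimination. C5 remains cis-fused, the thermodynamic arrangement α to the new ketone.

Step 11
Reactants: 16 1β,8-dimethyl-6β-[4-(triisopropylsilyloxy)benzoyloxy]-cis-bicyclo[4.3.0]nonane-4,10-dione (C8 epimers)
Product: 17 4α-hydroxy-4β-isopropyl-1β,8-dimethyl-6β-[4-(triisopropylsilyloxy)benzoyloxy]-cis-bicyclo[4.3.0]nonan-10-one (C8 epimers)
Conditions: i-PrMgCl, CeCl3, THF, −78 °C
Reagents that add atoms: isopropylmagnesium chloride, CC(C)[Mg]Cl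
Why: Organocerium addition to a ketone: the cerium reagent is weakly basic, so addition should outrun enolisation and loss of the C6 aroate, and it leaves esters and the much more hindered C10 ketone (between quaternary C1 and methyl-bearing C8). The nucleophile comes from the convex β face of the cis-fused bicycle, anti to C6 and C10, which gives the 4α-hydroxy-4β-isopropyl centre.

Step 12
Reactants: 17 4α-hydroxy-4β-isopropyl-1β,8-dimethyl-6β-[4-(triisopropylsilyloxy)benzoyloxy]-cis-bicyclo[4.3.0]nonan-10-one (C8 epimers)
Product: 18 4β-isopropyl-1β,8-dimethyl-6β-[4-(triisopropylsilyloxy)benzoyloxy]-4α,10-bis(trimethylsilyloxy)-cis-bicyclo[4.3.0]non-8(10)-ene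
Conditions: TMSOTf, Et3N, CH2Cl2, 0 °C to rt
Reagents that add atoms: trimethylsilyl trifluoromethanesulfonate, C[Si](C)(C)OS(=O)(=O)C(F)(F)F
Why: Soft enolisation and silylation; C10 can enolise only toward C8 because C1 is quaternary, and the tertiary hydroxyl is silylated at the same time.

Step 13
Reactants: 18 4β-isopropyl-1β,8-dimethyl-6β-[4-(triisopropylsilyloxy)benzoyloxy]-4α,10-bis(trimethylsilyloxy)-cis-bicyclo[4.3.0]non-8(10)-ene
Product: 19 8,10-methano adduct of 18 (C9 as the cyclopropane CH2; 10-trimethylsilyloxy cyclopropane)
Conditions: Et2Zn, CH2I2, CH2Cl2, 0 °C to rt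
Reagents that add atoms: diiodomethane, ICI
Why: Simmons–Smith cyclopropanation in the Furukawa variant, for which electron-rich silyl enol ethers are the most reactive alkenes; the ester carbonyls do not react. The cyclopropane stereocentres are lost in step 14.

Step 14
Reactants: 19 8,10-methano adduct of 18 (C9 as the cyclopropane CH2; 10-trimethylsilyloxy cyclopropane)
Product: 21 4α-hydroxy-4β-isopropyl-1β,8-dimethyl-6β-[4-(triisopropylsilyloxy)benzoyloxy]-cis-bicyclo[5.3.0]dec-8-en-10-one, via β-chloro ketone 20 (not isolated)
Conditions: FeCl3, DMF, 0 °C, 1 M HCl work-up; then NaOAc, MeOH, 65 °C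
Reagents that add atoms: none
Why: Saegusa–Ito ring expansion: FeCl3 oxidises the silyloxycyclopropane to an oxy radical, the internal C8–C10 bond breaks to the tertiary C8 radical, and this takes chlorine from FeCl3; NaOAc then removes HCl through the C9 enolate to give the conjugated enone. C9 is thereby inserted between C8 and C10 and the C8=C9 bond is placed; the acidic work-up frees the tertiary hydroxyl.

Step 15
Reactants: 21 4α-hydroxy-4β-isopropyl-1β,8-dimethyl-6β-[4-(triisopropylsilyloxy)benzoyloxy]-cis-bicyclo[5.3.0]dec-8-en-10-one
Product: 22 4β-isopropyl-1β,8-dimethyl-6β-[4-(triisopropylsilyloxy)benzoyloxy]-cis-bicyclo[5.3.0]dec-8-ene-4α,10α-diol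
Conditions: NaBH4, CeCl3·7H2O, MeOH, −78 to −40 °C
Reagents that add atoms: none
Why: Luche reduction, 1,2-selective for the enone and without action on the esters. With the fully substituted C4 equatorial on the seven-membered ring, the C1–C2 bond stands perpendicular to the carbonyl plane on the α face and the C15 methyl lies near that plane, so hydride is expected to add anti to C2 from the β face and give the 10α-alcohol.

Step 16
Reactants: 22 4β-isopropyl-1β,8-dimethyl-6β-[4-(triisopropylsilyloxy)benzoyloxy]-cis-bicyclo[5.3.0]dec-8-ene-4α,10α-diol; 23 tiglic acid [(E)-2-methylbut-2-enoic acid]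
Product: 25 4α-hydroxy-4β-isopropyl-1β,8-dimethyl-6β-[4-(triisopropylsilyloxy)benzoyloxy]-cis-bicyclo[5.3.0]dec-8-en-10α-yl (E)-2-methylbut-2-enoate, via mixed anhydride 24 (not isolated)
Conditions: 2,4,6-trichlorobenzoyl chloride, Et3N, THF, rt; then 22, DMAP, toluene, 40 °C
Reagents that add atoms: none
Why: Yamaguchi esterification, suited to a hindered secondary alcohol next to a quaternary carbon; the tertiary C4 hydroxyl does not react, and the (E)-geometry of the tigloyl group is the stable one.

Step 17
Reactants: 25 4α-hydroxy-4β-isopropyl-1β,8-dimethyl-6β-[4-(triisopropylsilyloxy)benzoyloxy]-cis-bicyclo[5.3.0]dec-8-en-10α-yl (E)-2-methylbut-2-enoate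
Product: 26 (1R,4R,5S,6S,10S)-4-hydroxy-6-(4-hydroxybenzoyloxy)-4-isopropyl-1,8-dimethyl-cis-bicyclo[5.3.0]dec-8-en-10-yl (E)-2-methylbut-2-enoate (CNP0273650.3)
Conditions: TBAF, AcOH, THF, 0 °C
Reagents that add atoms: none
Why: Fluoride cleavage of an aryl silyl ether, much faster than any reaction of the two esters; acetic acid buffers the phenoxide so that neither acyl migration nor loss of the allylic tiglate can start.

## Compound list

1 | 2,6-dimethylbenzene-1,4-diol (2,6-dimethylhydroquinone) | Cc1cc(O)cc(C)c1O | starting material
2 | 3-bromopropanoic acid | OC(=O)CCBr | starting material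
3 | 3-bromo-1-(3,6-dihydroxy-2,4-dimethylphenyl)propan-1-one | O=C(CCBr)c1c(O)cc(C)c(O)c1C | intermediate
4 | 3-bromo-1-[2,4-dimethyl-3,6-bis(trimethylsilyloxy)phenyl]propan-1-one | O=C(CCBr)c1c(O[Si](C)(C)C)cc(C)c(O[Si](C)(C)C)c1C | intermediate (not isolated)
5 | (1S)-3-bromo-1-[2,4-dimethyl-3,6-bis(trimethylsilyloxy)phenyl]propan-1-ol | O[C@@H](CCBr)c1c(O[Si](C)(C)C)cc(C)c(O[Si](C)(C)C)c1C | intermediate (not isolated)
6 | 2-[(1S)-3-bromo-1-hydroxypropyl]-3,5-dimethylbenzene-1,4-diol | O[C@@H](CCBr)c1c(O)cc(C)c(O)c1C | intermediate
7 | (4S)-4-(2-bromoethyl)-2,2,5,7-tetramethyl-4H-1,3-benzodioxin-6-ol | BrCC[C@@H]1OC(C)(C)Oc2cc(C)c(O)c(C)c21 | intermediate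
8 | (1R,4S)-4,6-(isopropylidenedioxy)-1,8-dimethylbicyclo[4.3.0]nona-5,7-dien-10-one (C15 β, H4 β) | O=C1C(C)=CC2=C3[C@H](CC[C@@]13C)OC(C)(C)O2 | intermediate
9 | (1R,4S,5R)-4α-hydroxy-1β,8-dimethyl-cis-bicyclo[4.3.0]non-7-ene-6,10-dione | O=C1C(C)=CC(=O)[C@H]2[C@@H](O)CC[C@@]12C | intermediate
10 | (1R,4S,5R)-4α-hydroxy-1β,8-dimethyl-cis-bicyclo[4.3.0]nonane-6,10-dione (C8 epimers) | O=C1C(C)CC(=O)[C@H]2[C@@H](O)CC[C@@]12C | intermediate
11 | 4α,6β-dihydroxy-1β,8-dimethyl-cis-bicyclo[4.3.0]nonan-10-one (C8 epimers) | O=C1C(C)C[C@H](O)[C@H]2[C@@H](O)CC[C@@]12C | intermediate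
12 | 4-hydroxybenzoic acid | OC(=O)c1ccc(O)cc1 | starting material
13 | triisopropylsilyl 4-(triisopropylsilyloxy)benzoate | CC(C)[Si](C(C)C)(C(C)C)OC(=O)c1ccc(O[Si](C(C)C)(C(C)C)C(C)C)cc1 | intermediate (not isolated)
14 | 4-(triisopropylsilyloxy)benzoic acid | OC(=O)c1ccc(O[Si](C(C)C)(C(C)C)C(C)C)cc1 | intermediate
15 | 4α-hydroxy-1β,8-dimethyl-6β-[4-(triisopropylsilyloxy)benzoyloxy]-cis-bicyclo[4.3.0]nonan-10-one (C8 epimers) | O=C1C(C)C[C@H](OC(=O)c3ccc(O[Si](C(C)C)(C(C)C)C(C)C)cc3)[C@H]2[C@@H](O)CC[C@@]12C | intermediate
16 | 1β,8-dimethyl-6β-[4-(triisopropylsilyloxy)benzoyloxy]-cis-bicyclo[4.3.0]nonane-4,10-dione (C8 epimers) | O=C1C(C)C[C@H](OC(=O)c3ccc(O[Si](C(C)C)(C(C)C)C(C)C)cc3)[C@H]2C(=O)CC[C@@]12C | intermediate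
17 | 4α-hydroxy-4β-isopropyl-1β,8-dimethyl-6β-[4-(triisopropylsilyloxy)benzoyloxy]-cis-bicyclo[4.3.0]nonan-10-one (C8 epimers) | O=C1C(C)C[C@H](OC(=O)c3ccc(O[Si](C(C)C)(C(C)C)C(C)C)cc3)[C@H]2[C@](O)(C(C)C)CC[C@@]12C | intermediate
18 | 4β-isopropyl-1β,8-dimethyl-6β-[4-(triisopropylsilyloxy)benzoyloxy]-4α,10-bis(trimethylsilyloxy)-cis-bicyclo[4.3.0]non-8(10)-ene | C[Si](C)(C)OC1=C(C)C[C@H](OC(=O)c3ccc(O[Si](C(C)C)(C(C)C)C(C)C)cc3)[C@H]2[C@](O[Si](C)(C)C)(C(C)C)CC[C@@]12C | intermediate
19 | 8,10-methano adduct of 18 (C9 as the cyclopropane CH2; 10-trimethylsilyloxy cyclopropane, cyclopropane epimers) | C[Si](C)(C)OC13CC3(C)C[C@H](OC(=O)c4ccc(O[Si](C(C)C)(C(C)C)C(C)C)cc4)[C@H]2[C@](O[Si](C)(C)C)(C(C)C)CC[C@@]12C | intermediate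
20 | 8-chloro-4α-hydroxy-4β-isopropyl-1β,8-dimethyl-6β-[4-(triisopropylsilyloxy)benzoyloxy]-cis-bicyclo[5.3.0]decan-10-one (C8 epimers) | O=C1CC(C)(Cl)C[C@H](OC(=O)c3ccc(O[Si](C(C)C)(C(C)C)C(C)C)cc3)[C@H]2[C@](O)(C(C)C)CC[C@@]12C | intermediate (not isolated)
21 | 4α-hydroxy-4β-isopropyl-1β,8-dimethyl-6β-[4-(triisopropylsilyloxy)benzoyloxy]-cis-bicyclo[5.3.0]dec-8-en-10-one | O=C1C=C(C)C[C@H](OC(=O)c3ccc(O[Si](C(C)C)(C(C)C)C(C)C)cc3)[C@H]2[C@](O)(C(C)C)CC[C@@]12C | intermediate
22 | 4β-isopropyl-1β,8-dimethyl-6β-[4-(triisopropylsilyloxy)benzoyloxy]-cis-bicyclo[5.3.0]dec-8-ene-4α,10α-diol | O[C@H]1C=C(C)C[C@H](OC(=O)c3ccc(O[Si](C(C)C)(C(C)C)C(C)C)cc3)[C@H]2[C@](O)(C(C)C)CC[C@@]12C | intermediate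
23 | tiglic acid [(E)-2-methylbut-2-enoic acid] | C/C=C(\C)C(=O)O | starting material
24 | (E)-2-methylbut-2-enoic 2,4,6-trichlorobenzoic anhydride | C/C=C(\C)C(=O)OC(=O)c1c(Cl)cc(Cl)cc1Cl | intermediate (not isolated)
25 | 4α-hydroxy-4β-isopropyl-1β,8-dimethyl-6β-[4-(triisopropylsilyloxy)benzoyloxy]-cis-bicyclo[5.3.0]dec-8-en-10α-yl (E)-2-methylbut-2-enoate | C/C=C(\C)C(=O)O[C@H]1C=C(C)C[C@H](OC(=O)c3ccc(O[Si](C(C)C)(C(C)C)C(C)C)cc3)[C@H]2[C@](O)(C(C)C)CC[C@@]12C | intermediate
26 | (1R,4R,5S,6S,10S)-4-hydroxy-6-(4-hydroxybenzoyloxy)-4-isopropyl-1,8-dimethyl-cis-bicyclo[5.3.0]dec-8-en-10-yl (E)-2-methylbut-2-enoate (CNP0273650.3) | C/C=C(\C)C(=O)O[C@H]1C=C(C)C[C@H](OC(=O)c2ccc(O)cc2)[C@@H]2[C@@]1(C)CC[C@@]2(O)C(C)C | target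

## Step count and uncertain steps

Total: 17 steps. Longest linear sequence: 16 steps (steps 1–7 and 9–17, from 1); step 8 is a one-step side branch.

**Step 4 (key step).** The closure is geometrically demanding, because the nucleophilic carbon is part of the arene and the chain must bend out of its plane. It may therefore be outrun by bimolecular alkylation, by loss of HBr, or by attack through C6, which is para to the phenoxide oxygen and as near to C2 as C1. The dienone may also dimerise by cycloaddition if it is stored. The fallback keeps the C1–C2 disconnection but changes the substrate design, so that selectivity rests on steric screening of C6 instead of on acetal ring strain, and the unmasking changes from acid to fluoride. It sets out from 6: t-Bu2Si(OTf)2 and 2,6-lutidine in CH2Cl2 at 0 °C should give the silylene-bridged bromide F1, whose two tert-butyl groups stand above and below C6 and whose longer Si–O bonds ease the pseudoaxial chain toward C1. Closure with t-BuOK in t-BuOH should give the silylene-bridged dienone F2, and HF·pyridine in wet THF cleaves both Si–O bonds and returns to the route at 9.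

**Step 9.** Acylation may spread over both hydroxyls or reach O4, because the two secondary alcohols differ only in their steric surroundings. The fallback sets out from 10 and makes the difference chemical. An Evans–Tishchenko reduction (SmI2 cat., acetaldehyde, THF, −10 °C) reduces C6 with the same intramolecular delivery and leaves the acyl group on the delivering oxygen, which should give the 4α-acetoxy-6β-alcohol F3. Esterification of the only free hydroxyl with 14 (DCC, DMAP) gives the acetate aroate F4, and Mg(OMe)2 in MeOH at 0 °C removes the acetate ahead of the electron-rich aroate and returns at 15.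

**Step 11.** The bulky, reducing isopropyl nucleophile may transfer a β-hydride or deprotonate C5 in place of adding, and the C5 enolate would expel the C6 aroate. The fallback sets out from 16 and uses a nucleophile that has no β-hydrogen to transfer and is smaller: isopropenylmagnesium bromide with CeCl3 in THF at −78 °C should give the 4β-isopropenyl carbinol F5, and hydrogenation (H2, Pd/C, EtOAc; no other alkene is present at this stage) returns at 17.

**Step 13.** Cyclopropanation may stall, because the silyl enol ether is tetrasubstituted and flanked by quaternary C1. The fallback sets out from 17 and inserts C9 as a diazoalkane carbon. Trimethylsilyldiazomethane with AlMe3 in CH2Cl2 (−78 to 0 °C) should add to the C10 ketone and let the less substituted C8 migrate, giving the 9-trimethylsilyl cycloheptanone F6. Dilute HCl removes the silyl group to give cycloheptanone F7, and dehydrogenation with 2-iodoxybenzoic acid in DMSO at 70 °C, which can only occur toward C9–C8, returns at 21.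

**Step 15.** Facial selectivity may be poor or reversed, because the C15 methyl and the C2 methylene flank the two faces of the C10 carbonyl and the preference rests on ring conformation. The fallback sets out from 21 and accepts the other epimer. If hydride adds from the α face, the 10β-alcohol F8 forms, and Mitsunobu esterification of F8 with tiglic acid 23 (PPh3, diisopropyl azodicarboxylate, toluene, 0 °C to rt) inverts C10 while installing the ester and returns at 25.

## Further compounds

F1 | step 4 | (4S)-4-(2-bromoethyl)-2,2-di-tert-butyl-5,7-dimethyl-4H-1,3,2-benzodioxasilin-6-ol | BrCC[C@@H]1O[Si](C(C)(C)C)(C(C)(C)C)Oc2cc(C)c(O)c(C)c21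
F2 | step 4 | (1R,4S)-4,6-(di-tert-butylsilylenedioxy)-1,8-dimethylbicyclo[4.3.0]nona-5,7-dien-10-one | O=C1C(C)=CC2=C3[C@H](CC[C@@]13C)O[Si](C(C)(C)C)(C(C)(C)C)O2
F3 | step 9 | 4α-acetoxy-6β-hydroxy-1β,8-dimethyl-cis-bicyclo[4.3.0]nonan-10-one (C8 epimers) | O=C1C(C)C[C@H](O)[C@H]2[C@@H](OC(C)=O)CC[C@@]12C
F4 | step 9 | 4α-acetoxy-1β,8-dimethyl-6β-[4-(triisopropylsilyloxy)benzoyloxy]-cis-bicyclo[4.3.0]nonan-10-one (C8 epimers) | O=C1C(C)C[C@H](OC(=O)c3ccc(O[Si](C(C)C)(C(C)C)C(C)C)cc3)[C@H]2[C@@H](OC(C)=O)CC[C@@]12C
F5 | step 11 | 4α-hydroxy-4β-isopropenyl-1β,8-dimethyl-6β-[4-(triisopropylsilyloxy)benzoyloxy]-cis-bicyclo[4.3.0]nonan-10-one (C8 epimers) | O=C1C(C)C[C@H](OC(=O)c3ccc(O[Si](C(C)C)(C(C)C)C(C)C)cc3)[C@H]2[C@](O)(C(C)=C)CC[C@@]12C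
F6 | step 13 | 4α-hydroxy-4β-isopropyl-1β,8-dimethyl-6β-[4-(triisopropylsilyloxy)benzoyloxy]-9-trimethylsilyl-cis-bicyclo[5.3.0]decan-10-one (C8, C9 epimers) | O=C1C([Si](C)(C)C)C(C)C[C@H](OC(=O)c3ccc(O[Si](C(C)C)(C(C)C)C(C)C)cc3)[C@H]2[C@](O)(C(C)C)CC[C@@]12C
F7 | step 13 | 4α-hydroxy-4β-isopropyl-1β,8-dimethyl-6β-[4-(triisopropylsilyloxy)benzoyloxy]-cis-bicyclo[5.3.0]decan-10-one (C8 epimers) | O=C1CC(C)C[C@H](OC(=O)c3ccc(O[Si](C(C)C)(C(C)C)C(C)C)cc3)[C@H]2[C@](O)(C(C)C)CC[C@@]12C
F8 | step 15 | 4β-isopropyl-1β,8-dimethyl-6β-[4-(triisopropylsilyloxy)benzoyloxy]-cis-bicyclo[5.3.0]dec-8-ene-4α,10β-diol | O[C@@H]1C=C(C)C[C@H](OC(=O)c3ccc(O[Si](C(C)C)(C(C)C)C(C)C)cc3)[C@H]2[C@](O)(C(C)C)CC[C@@]12C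
A1 | alternative 1 | 10-hydroxy-1,8-dimethylbicyclo[5.3.0]deca-5,8-dien-4-one ethylene ketal (cycloheptadienol) | O[C@H]1C=C(C)CC=C2[C@@]1(C)CCC23OCCO3
A2 | alternative 2 | cis-fused 4-(tert-butyldimethylsilyloxy)-1-methylbicyclo[5.3.0]decane-6,10-dione 10-ethylene ketal | C[C@@]12CC[C@@H](O[Si](C)(C)C(C)(C)C)[C@@H]1C(=O)CCCC23OCCO3
A3 | alternative 3 | cis-fused 4-isopropyl-1-methyl-8-methylene-4-(triethylsilyloxy)bicyclo[5.3.0]decane-6,10-dione | O=C1CC(=C)CC(=O)[C@@H]2[C@@]1(C)CC[C@@]2(O[Si](CC)(CC)CC)C(C)C
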